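**Retrosynthetic overview**

1. Locants: unit A = C1–C11 (C1 lactone C=O, C3=C8 butylidene, C3a=C7a, sp3 C6 and C7); unit B primed (C6′ carbinol, C4′ and C7′ bridgeheads); the units are joined by C6–C7′ and C7–C4′.
2. Both butenolides: Pd-catalysed carbonylative lactonisation of β-triflyloxy enones (C1 and C1′ from CO); the pentanoyl units come from enolate C-acylation (A) and from a 1,5-O→C acyl shift of the C6′ ester (B).
3. C6′–C7′: intramolecular aldol addition of the C7a′ ketone (enol carbon C7′) to a C4′–CH2–CHO arm, which closes the carbocycle of unit B as a bicyclo[2.2.2]octanone.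
4. Enabling feature: the C6′ carbinol is β to C7a′, and C7′/C4′ are 1,4-related on the cyclohexane C6–C7–C4′–C3a′–C7a′–C7′. Once butenolide B is unravelled to a C7a′ ketone, C6′–C7′ is an aldol bond. C7′ then becomes a bridgehead, which forbids dehydration and leaves C3a′ as the only enolisable position.
5. The cis-fused core (C6, C7, C4′ all-cis) comes from a catalytic asymmetric endo Diels–Alder reaction of a 2-silyloxy diene with cyclohex-2-enone. Ring order: carbocycle A (given) → cyclohexene C6/C7/C4′/C3a′/C7a′/C7′ → butenolide A → carbocycle of unit B (aldol) → butenolide B.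

Key step: step 8

Assumption (chemistry): the antipode of the oxazaborolidinium catalyst in step 3 is assigned from its α-C–H···O binding model for cyclic enones; if the facial sense proves opposite, the mirror-image catalyst is used and nothing else changes.
Remark: the β-dicarbonyl compounds 8 and 15 are written as single enol tautomers.

**Route**

Step 1
Reactants: 1 but-3-en-2-one; 2 tert-butyl(but-3-en-1-yloxy)dimethylsilane
Product: 3 (E)-6-[(tert-butyldimethylsilyl)oxy]hex-3-en-2-one
Conditions: 1 (3 equiv), second-generation Hoveyda–Grubbs catalyst [RuCl2(=CH-C6H4-2-O-i-Pr)(H2IMes)] (3 mol%), CH2Cl2, 40 °C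
Reagents that add atoms: none
Why: olefin cross-metathesis of an enone with a terminal alkene should favour the hetero-coupled product and give the (E)-enone under thermodynamic control.

Step 2
Reactants: 3
Product: 4 (E)-6-[(tert-butyldimethylsilyl)oxy]-2-[(triisopropylsilyl)oxy]hexa-1,3-diene
Conditions: i-Pr3SiOTf, Et3N, CH2Cl2, 0 °C
Reagents that add atoms: triisopropylsilyl trifluoromethanesulfonate, CC(C)[Si](C(C)C)(C(C)C)OS(=O)(=O)C(F)(F)F
Why: silyl triflate/amine enolisation of a methyl enone should remove an α′-methyl proton and give the cross-conjugated 2-silyloxy diene, leaving the (E)-alkene untouched.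

Step 3
Reactants: 4; 5 cyclohex-2-en-1-one
Product: 6 (4aR,8S,8aR)-8-{2-[(tert-butyldimethylsilyl)oxy]ethyl}-6-[(triisopropylsilyl)oxy]-3,4,4a,5,8,8a-hexahydronaphthalen-1(2H)-one (cis ring fusion; side chain cis to the C8a–C1 bond)
Conditions: (S)-1-(2-methylphenyl)-3,3-diphenyltetrahydro-1H,3H-pyrrolo[1,2-c][1,3,2]oxazaborole (20 mol%), HN(SO2CF3)2 (16 mol%), CH2Cl2, −78 → −40 °C
Reagents that add atoms: none
Why: Lewis acid-catalysed enantioselective Diels–Alder reaction in which the 2-silyloxy and 4-alkyl groups both direct the unsubstituted diene terminus to the enone β-carbon, the endo transition state with the (E)-diene places the side chain, the C8a–C1 bond and the C4a–C4 bond all cis, and the chiral oxazaborolidinium ion should expose the C2-Si/C3-Si face of the enone.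

Step 4
Reactants: 6; 7 pentanoyl chloride
Product: 8 2-pentanoyl derivative of 6 (C1 enol tautomer; stereocentres as in 6)
Conditions: LiN(SiMe3)2 (2.1 equiv), THF, −78 °C; then 7 (1.05 equiv), −78 → 0 °C
Reagents that add atoms: none
Why: kinetic deprotonation of the α-branched ketone by the hindered amide should occur at the CH2 side, and Claisen-type C-acylation follows, the second equivalent of base storing the product as its diketonate while the silyl enol ether masks the other ketone.

Step 5
Reactants: 8
Product: 9 C1 enol triflate of 8 (β-triflyloxy enone; stereocentres as in 6)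
Conditions: (CF3SO2)2O, i-Pr2NEt, CH2Cl2, −78 °C
Reagents that add atoms: trifluoromethanesulfonic anhydride, O=S(=O)(OS(=O)(=O)C(F)(F)F)C(F)(F)F
Why: O-sulfonylation of the enolised 2-acylcyclohexanone is expected at the ring oxygen, because the endocyclic enol is the favoured tautomer and the alternative is a strained exocyclic tetrasubstituted alkene.

Step 6
Reactants: 9
Product: 10 butenolide A closed: (Z)-3-butylidene-4,5,6,7-tetrahydrophthalide fused at C6–C7 to the cyclohexene that carries the C7a′ triisopropylsilyl enol ether (C7a′=C3a′) and the C4′ 2-(silyloxy)ethyl arm; H6, H7 and H4′ all cis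
Conditions: Pd(OAc)2 (5 mol%), Ph2P(CH2)3PPh2 (6 mol%), Et3N, CO (1 atm), DMF, 60 °C
Reagents that add atoms: carbon monoxide, [C-]#[O+]
Why: carbonylative lactonisation in which zerovalent palladium inserts into the C–OTf bond, CO insertion gives an acylpalladium species and the enol oxygen of the neighbouring pentanoyl ketone closes the lactone, the (Z)-butylidene being the less strained geometry.

Step 7
Reactants: 10
Product: 11 keto alcohol (C7a′ ketone, C4′–CH2CH2OH arm; butenolide A unchanged)
Conditions: 48% aq. HF, MeCN, 0 → 23 °C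
Reagents that add atoms: none
Why: acidic fluoride should cleave the primary silyl ether and protodesilylate the enol ether to the ketone, conditions under which the enol lactone is stable.

Step 8
Reactants: 11
Product: 13 aldol product (6′-hydroxy-7a′-ketone with the bicyclo[2.2.2]octanone; hydroxyl syn to the ketone bridge; ring A syn to the C5′–C6′ bridge), via keto aldehyde 12 (not isolated)
Conditions: Dess–Martin periodinane, CH2Cl2, 0 → 23 °C; then TsOH·H2O (20 mol%), 23 °C, same flask
Reagents that add atoms: none
Why: Dess–Martin oxidation gives δ-keto aldehyde 12, and acid-catalysed enolisation of the C7a′ ketone toward C7′ is followed by addition of C7′ to the protonated aldehyde carbon C6′, an intramolecular aldol addition. The closest known reaction type is the acid-mediated cyclisation of 3-(2-oxoethyl)cyclohexanones to 6-hydroxybicyclo[2.2.2]octan-2-ones. The one ring closed (C7′–C7a′–C3a′–C4′–C5′–C6′, the carbocycle of unit B) forms in 6-(enolendo)-exo-trig mode through a boat transition state and completes the bicyclo[2.2.2]octane. C7′ can only be bonded on the face that carries the C4′ arm, so its configuration follows from the all-cis array of step 3 and puts ring A syn to the new C5′–C6′ bridge; at C6′ the hydroxyl should take the position syn to the ketone bridge, because the epimer pushes it against C5–H2 of ring A and loses the O–H···O=C hydrogen bond, and the reversible aldol lets this preference assert itself. The step needs chemo- and regioselectivity among enolisable sites: the C3a′ enol would have to close a four-membered ring, butenolide A is not enolised by acid (a free ring A ketone could close a bicyclo[3.3.1]nonane instead, which is why it is converted first), and dehydration is excluded because C7′ becomes a bridgehead.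

Step 9
Reactants: 13; 7 pentanoyl chloride
Product: 14 6′-O-pentanoate of 13
Conditions: pyridine, CH2Cl2, 0 °C
Reagents that add atoms: none
Why: O-acylation of the secondary alcohol with an acid chloride; β-elimination of the β-acyloxy ketone cannot occur because the carbon between the two groups is a bridgehead.

Step 10
Reactants: 14
Product: 15 3a′-pentanoyl-7a′-ketone with free 6′-hydroxyl (drawn as the C7a′ enol)
Conditions: MgBr2·OEt2 (2.5 equiv), i-Pr2NEt (3 equiv), CH2Cl2, 23 °C; aq. NH4Cl
Reagents that add atoms: none
Why: Proposed new method: magnesium should chelate the C7a′ ketone and the ester oxygen, the amine removes the only enolisable proton (C3a′–H), and the magnesium enolate attacks the ester carbonyl, which is held over the same face because C6′–O lies syn to the C7a′–C3a′ bridge (six-membered transition state); collapse of the tetrahedral intermediate gives the chelated magnesium β-diketonate, which drives this 1,5-O→C acyl shift, and the closest known reaction types are the Baker–Venkataraman rearrangement of o-acyloxyaryl ketones and the MgBr2/amine soft-enolisation C-acylation of ketones.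

Step 11
Reactants: 15
Product: 16 C7a′ enol triflate of 15 (β-triflyloxy enone; free 6′-hydroxyl)
Conditions: PhN(SO2CF3)2, i-Pr2NEt, DMF, 23 °C
Reagents that add atoms: N-phenylbis(trifluoromethanesulfonimide), O=S(=O)(N(c1ccccc1)S(=O)(=O)C(F)(F)F)C(F)(F)F
Why: the amine deprotonates only the β-diketone, and the mild triflyl donor should sulfonylate the enolate at the ring oxygen (endocyclic enol, no exocyclic tetrasubstituted alkene) while leaving the neutral secondary alcohol untouched.

Step 12
Reactants: 16
Product: 17 CNP0289078.1 (target)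
Conditions: Pd(OAc)2 (5 mol%), Ph2P(CH2)3PPh2 (6 mol%), Et3N, CO (1 atm), DMF, 60 °C
Reagents that add atoms: carbon monoxide, [C-]#[O+]
Why: the same carbonylative lactonisation as in step 6 should close butenolide B with (Z)-geometry, and the free C6′ hydroxyl cannot intercept the acylpalladium because the lactone it would form needs a twisted bridgehead-type alkene.

**Compound list**

1 | but-3-en-2-one | CC(=O)C=C | starting material
2 | tert-butyl(but-3-en-1-yloxy)dimethylsilane | C=CCCO[Si](C)(C)C(C)(C)C | starting material
3 | (E)-6-[(tert-butyldimethylsilyl)oxy]hex-3-en-2-one | CC(=O)/C=C/CCO[Si](C)(C)C(C)(C)C | intermediate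
4 | (E)-6-[(tert-butyldimethylsilyl)oxy]-2-[(triisopropylsilyl)oxy]hexa-1,3-diene | C=C(O[Si](C(C)C)(C(C)C)C(C)C)/C=C/CCO[Si](C)(C)C(C)(C)C | intermediate
5 | cyclohex-2-en-1-one | O=C1C=CCCC1 | starting material
6 | (4aR,8S,8aR)-8-{2-[(tert-butyldimethylsilyl)oxy]ethyl}-6-[(triisopropylsilyl)oxy]-3,4,4a,5,8,8a-hexahydronaphthalen-1(2H)-one | O=C2CCC[C@@H]1CC(O[Si](C(C)C)(C(C)C)C(C)C)=C[C@H](CCO[Si](C)(C)C(C)(C)C)[C@H]21 | intermediate
7 | pentanoyl chloride | CCCCC(=O)Cl | starting material
8 | 2-pentanoyl derivative of 6, C1 enol tautomer | OC2=C(C(=O)CCCC)CC[C@@H]1CC(O[Si](C(C)C)(C(C)C)C(C)C)=C[C@H](CCO[Si](C)(C)C(C)(C)C)[C@H]21 | intermediate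
9 | C1 enol triflate of 8 | O=S(=O)(OC2=C(C(=O)CCCC)CC[C@@H]1CC(O[Si](C(C)C)(C(C)C)C(C)C)=C[C@H](CCO[Si](C)(C)C(C)(C)C)[C@H]21)C(F)(F)F | intermediate
10 | butenolide A with C7a′ silyl enol ether and silyl-protected C4′ arm | CCC/C=C1\OC(=O)C2=C1CC[C@@H]1CC(O[Si](C(C)C)(C(C)C)C(C)C)=C[C@H](CCO[Si](C)(C)C(C)(C)C)[C@H]21 | intermediate
11 | keto alcohol (C7a′ ketone, C4′ 2-hydroxyethyl arm) | CCC/C=C1\OC(=O)C2=C1CC[C@@H]1CC(=O)C[C@H](CCO)[C@H]21 | intermediate
12 | keto aldehyde (C7a′ ketone, C4′ 2-oxoethyl arm) | CCC/C=C1\OC(=O)C2=C1CC[C@@H]1CC(=O)C[C@H](CC=O)[C@H]21 | intermediate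
13 | aldol product, 6′-hydroxy-7a′-ketone | CCC/C=C1\OC(=O)C2=C1CC[C@@H]1[C@H]3C(=O)C[C@H](C[C@@H]3O)[C@H]21 | intermediate
14 | 6′-O-pentanoate of 13 | CCC/C=C1\OC(=O)C2=C1CC[C@@H]1[C@H]3C(=O)C[C@H](C[C@@H]3OC(=O)CCCC)[C@H]21 | intermediate
15 | 3a′-pentanoyl-7a′-ketone, C7a′ enol tautomer, free 6′-hydroxyl | CCC/C=C1\OC(=O)C2=C1CC[C@@H]1[C@H]3C(O)=C(C(=O)CCCC)[C@H](C[C@@H]3O)[C@H]21 | intermediate
16 | C7a′ enol triflate of 15 | CCC/C=C1\OC(=O)C2=C1CC[C@@H]1[C@H]3C(OS(=O)(=O)C(F)(F)F)=C(C(=O)CCCC)[C@H](C[C@@H]3O)[C@H]21 | intermediate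
17 | CNP0289078.1 | CCC/C=C1\OC(=O)C2=C1CC[C@@H]1[C@H]3C4=C(/C(=C/CCC)OC4=O)[C@H](C[C@@H]3O)[C@H]21 | target

**Totals**

Total step count: 12. Longest linear sequence: 12 steps (from 1 and 2 to 17).

**Steps most likely to fail**

1. Step 10 (proposed new method). The magnesium enolate may fail to reach the ester carbonyl through the strained cage-like tetrahedral intermediate, the transfer may stop at the O-acyl enol ester, or enolisation of butenolide A may compete. Fallback, from 13 back to 15: 13 is silylated (Et3SiOTf, 2,6-lutidine) to the triethylsilyl ether F1. Intermolecular C-acylation of the C7a′ ketone under soft enolisation (MgBr2·OEt2, i-Pr2NEt, 7) gives the silylated diketone F2. HF·pyridine then removes the silyl group and gives 15.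

2. Step 11. Sulfonylation may fall on the side-chain oxygen of the enolised diketone, especially if the C6′ hydroxyl hydrogen-bonds to the ring oxygen; the same question arises, less acutely, in step 5. Fallback, from 13 back to 16, with the enol triflate made from a mono-ketone so that its position is fixed: a boron aldol reaction (dicyclohexylboron chloride, Et3N, then pentanal) gives the β-hydroxy ketone F3. Both hydroxyls are silylated (t-BuMe2SiOTf, 2,6-lutidine) to the bis-silyl ether F4. The ketone, enolisable only toward C3a′, is converted to the enol triflate F5 with (CF3SO2)2O and 2,6-di-tert-butyl-4-methylpyridine. HF·pyridine gives the diol F6, and MnO2 oxidises only its allylic carbinol to give 16.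

3. Step 3. Facial or endo discrimination may be insufficient with a 4-substituted 2-silyloxy diene, or a stepwise Mukaiyama–Michael pathway may stop at the open-chain adduct. Fallback, from 4 and 5 back to 6: the cycloaddition is run with an achiral Lewis acid (Me2AlCl, CH2Cl2, −78 °C), which gives 6 together with its enantiomer ent-6 F7. A ketoreductase (NADPH-dependent alcohol dehydrogenase class, glucose/glucose dehydrogenase recycling, pH 7 buffer), chosen by screening, should reduce only the unwanted enantiomer to the alcohol F8. Unreacted 6 is then separated by chromatography.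

**Further compounds**

F1 | step 10 | 6′-O-triethylsilyl ether of 13 | CCC/C=C1\OC(=O)C2=C1CC[C@@H]1[C@H]3C(=O)C[C@H](C[C@@H]3O[Si](CC)(CC)CC)[C@H]21
F2 | step 10 | 6′-O-triethylsilyl ether of 15 | CCC/C=C1\OC(=O)C2=C1CC[C@@H]1[C@H]3C(O)=C(C(=O)CCCC)[C@H](C[C@@H]3O[Si](CC)(CC)CC)[C@H]21
F3 | step 11 | 3a′-(1-hydroxypentyl) derivative of 13 (new centres undefined) | CCC/C=C1\OC(=O)C2=C1CC[C@@H]1[C@H]3C(=O)C(C(O)CCCC)[C@H](C[C@@H]3O)[C@H]21
F4 | step 11 | bis(tert-butyldimethylsilyl) ether of F3 | CCC/C=C1\OC(=O)C2=C1CC[C@@H]1[C@H]3C(=O)C(C(O[Si](C)(C)C(C)(C)C)CCCC)[C@H](C[C@@H]3O[Si](C)(C)C(C)(C)C)[C@H]21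
F5 | step 11 | C7a′ enol triflate of F4 | CCC/C=C1\OC(=O)C2=C1CC[C@@H]1[C@H]3C(OS(=O)(=O)C(F)(F)F)=C(C(O[Si](C)(C)C(C)(C)C)CCCC)[C@H](C[C@@H]3O[Si](C)(C)C(C)(C)C)[C@H]21
F6 | step 11 | diol enol triflate (allylic carbinol undefined) | CCC/C=C1\OC(=O)C2=C1CC[C@@H]1[C@H]3C(OS(=O)(=O)C(F)(F)F)=C(C(O)CCCC)[C@H](C[C@@H]3O)[C@H]21
F7 | step 3 | ent-6, (4aS,8R,8aS) | O=C2CCC[C@H]1CC(O[Si](C(C)C)(C(C)C)C(C)C)=C[C@@H](CCO[Si](C)(C)C(C)(C)C)[C@@H]21
F8 | step 3 | C1 alcohol from ent-6 (carbinol configuration set by the enzyme) | OC2CCC[C@H]1CC(O[Si](C(C)C)(C(C)C)C(C)C)=C[C@@H](CCO[Si](C)(C)C(C)(C)C)[C@@H]21
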